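# Perlatolic acid by Diels–Alder benzannulation of ring B: synthesis design

## The problem

Perlatolic acid is a depside in which two 6-pentylresorcylic acid units are joined by a single aryl ester between the carboxyl carbon of ring A (the 2-hydroxy-4-methoxy-6-pentylbenzoyl unit) and the C4 oxygen of ring B (the 2-hydroxy-6-pentylbenzoic acid unit). There is no stereocenter and no ring fusion, so the task is to tell near-identical groups apart: four phenolic oxygens and two carboxyl groups must end in six different states (ring A with C2–OH free, C4–OMe and its carboxyl as the linking ester; ring B with C2–OH free, C4–O acylated and its carboxyl free). With no stereochemical relay, the only internal control elements are the hydrogen bonds or chelates between each carbonyl group and its ortho oxygen, which make an ortho hydroxyl a poor nucleophile and steer a Lewis acid to an ortho ether. The depside link is an activated aryl ester that will not outlast hydroxide, alkoxide or amine nucleophiles, so the ring B carboxyl cannot be freed by saponification. The electron-rich ortho-hydroxybenzoic acids decarboxylate on heating or in hot acid, so free acids should appear late and be handled cold. Both carboxyl carbons sit between two ortho substituents, which slows acyl transfer and calls for a strongly activated acyl donor in the coupling. Ring B can be built from open-chain pieces because C1 (carboxyl) and C6 (pentyl) are neighbours and correspond to the two sp carbons of an oct-2-ynoate, while C2 to C5 with oxygen on C2 and C4 map onto a 1,1,3-trioxygenated butadiene, so that a cycloaddition–aromatization delivers ring B with C4–OH free and C2–O as a methyl ether and the two phenols are differentiated as the ring is formed.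

## Retrosynthesis

**18 to 17.** The last operation is chosen first. No skeletal bond is cut: the C2–OH of ring B in perlatolic acid 18 is traced back to the methyl ether in acid 17. This ether is what the ring-forming step leaves on C2. It is the only methyl ether of the molecule that sits ortho to a carboxyl group, so a chelating boron Lewis acid can find it, while the ring A methoxy group, para to its carbonyl, offers no such handle. Cleaving it earlier, on benzyl ester 11, would expose a benzyl ester to the Lewis acid and would hand the coupling two free phenols. Left to the end, the step asks only that the aryl ester and the ring A ether survive at low temperature.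

**17 to 16.** The free carboxyl of 17 is masked as benzyl ester 16; the bond cut is the ester O–CH2Ph bond. A benzyl ester comes off under neutral, non-nucleophilic conditions, which the depside link demands. Placing the hydrogenolysis before the Lewis-acid step removes the only other Lewis-acid-labile group from the substrate of step 10. The forward step must cleave the benzylic C–O bond and leave the aryl ester alone.

**16 to 11 and 14.** The central disconnection is the depside C(=O)–O bond. It splits 16 into two fragments of nearly equal size, phenol 11 (ring B) and acid 14 (ring A). Cutting the ring B aryl–O bond instead would need an aryl C–O coupling on a hindered benzoate, and any cut inside a ring at this stage would give up convergence. Phenol 11 has exactly one free hydroxyl, so the acylation has no site selectivity to win. What is asked is an acyl donor strong enough for a di-ortho-substituted, electron-rich acid; the mixed anhydride 15 answers this, and the hydrogen-bonded C2–OH of 14 needs no protection.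

**14 to 13 to 12.** Ring A is not built. Acid 14 is olivetolic acid 12 with one methyl group added on the C4 oxygen. Cutting that O–CH3 bond together with the ester O–CH3 bond of methyl ester 13 leads back to 12. This is preferred to a de novo synthesis because the skeleton is already there and the hydrogen bond of the C2–OH differentiates the phenols. The forward steps ask for alkylation that stops at the non-chelated phenol and for hydrolysis of a hindered ester without decarboxylation.

**11 to 8 and 2.** Ring B is opened at C1–C2 and C5–C6. C1 and C6 with their carboxyl and pentyl groups become the alkyne carbons of benzyl oct-2-ynoate 2. C2 to C5 become diene 8, whose ketene-acetal carbon is the future C2 and whose silyloxy carbon is the future C4. Against a condensation that forms one ring bond at a time, this cut fixes the substitution pattern through the polarization of two stable, distillable partners. It also delivers the C4 oxygen free and the C2 oxygen etherified, the reverse of what alkylation of a resorcylate gives. The precursors are an acyclic ynoate and a four-carbon diene. The forward reaction has to be regioselective (ester next to the ketal carbon) and has to aromatize by loss of one methoxy group, passing through cycloadduct 9 and silyl ether 10.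

**8 to 7 to 6 to 3 and 4; 2 to 1.** Diene 8 is the silyl enol ether of vinylogous ester 7 (O–Si bond cut). Compound 7 comes from dichloro enone 6 by exchange of both C–Cl bonds. Enone 6 comes from acetyl chloride 3 and 1,1-dichloroethene 4 by C–C bond formation at the alkene CH2, through trichloro ketone 5. Ynoate 2 is the benzyl ester of oct-2-ynoic acid 1. All of these are functional-group operations on small commodity compounds.

## Roads not taken

Alternative 1: The cut falls in ring A: the C6–pentyl and C1–carboxyl bonds are both made on a preformed benzene. 1-Fluoro-3,5-dimethoxybenzene A1 is metalated between fluorine and a methoxy group by excess pentyllithium A2, and β-elimination gives 3,5-dimethoxybenzyne A3. A second equivalent of A2 adds to the aryne carbon of A3 remote from the neighbouring methoxy group. The aryllithium so formed, stabilized inductively by that methoxy group, is carboxylated to 2,4-dimethoxy-6-pentylbenzoic acid A4.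
- Merits: one flask, two bonds, an inexpensive arene and no ring synthesis. A4 is one chelation-controlled demethylation away from acid 14.
- Weak points: regiocontrol of the carbolithiation rests on an inductive bias alone. The product aryllithium can add to further A3. Metalation of A1 between its two methoxy groups gives an aryllithium that cannot eliminate fluoride and ends, after carboxylation, as a fluorinated by-product acid.
- The method answers the easier half of the target. Applied to ring B it would give two methyl ethers and no way to acylate the C4 oxygen selectively.
- Comparison: for ring A alone this road is as short as steps 6 and 7 and starts from cheaper material than 12. The chosen plan sets against it that its key step solves the harder ring and produces the C4–OH free.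

Alternative 2: Ring A is cut at C3–C4 and C1–C6 into a three-carbon 1,3-dinucleophile and a three-carbon 1,3-dielectrophile. 1-Methoxy-1,3-bis(trimethylsilyloxy)buta-1,3-diene A5 and 1,1-dimethoxyoct-1-en-3-one A6 are condensed under a strong Lewis acid. The terminal carbon of A5 adds to the ketene-acetal carbon of A6, the central carbon of A5 closes onto the ketone of A6, and aromatization gives methyl 2-hydroxy-4-methoxy-6-pentylbenzoate A7, which is the same substance as ester 13.
- Merits: the regiochemistry follows from the matching of the termini. The C4 methoxy group is installed in the ring-forming step, and the chelated C2–OH of A7 is free without any demethylation.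
- Weak points: both A5 and A6 are moisture-sensitive and each needs its own short preparation. The Lewis acid is stoichiometric. The product A7 is a compound that the chosen route reaches in one step from 12.
- The oxygen pattern produced (C4 alkylated, C2 free) is the opposite of what ring B needs for the coupling.
- Comparison: if 12 were not available, this would be the better entry to ring A, free of any natural-product-derived starting material. The chosen plan has only its shorter count to set against it, and this road could supply A7, that is 13, without touching the key step.

Alternative 3: Ring B is cut at C1–C6 only. The open-chain precursor is benzyl 3,5,7-trioxododecanoate A8. Under mild carbonate base A8 should undergo intramolecular aldol addition of C2 to the C7 ketone, dehydration and enolization to benzyl 2,4-dihydroxy-6-pentylbenzoate A9.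
- Merits: the closure is biomimetic. A9 is the classical depside coupling partner: its non-chelated C4–OH is acylated in preference to the chelated C2–OH, and hydrogenolysis then ends the synthesis. No Lewis-acid step on the finished depside is needed, and the endgame is one step shorter than in the chosen plan.
- Weak points: A8 must be assembled by polyanion acylation, which a benzyl ester tolerates poorly. A8 is a mixture of enol tautomers that can lactonize to a pyrone or close in the Claisen sense (C6 onto C1) to an acylphloroglucinol. The desired mode depends on conditions, not on the structure.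
- Comparison: the chosen plan secures the regiochemistry of ring closure by the polarization of two stable partners and gives a product with a single free phenol. It pays for this with the extra deprotection of step 10, which the road through A9 does not need.

Key step: step 5

## Route

Assumption: the aryl trimethylsilyl ether formed in the cycloaddition–aromatization is taken to be cleaved in the dilute-acid work-up of step 5, so that phenol 11 is what is isolated; compounds 1, 3, 4 and 12 are taken as purchasable.

Step 1
Reactants: 1 oct-2-ynoic acid
Product: 2 benzyl oct-2-ynoate
Conditions: BnBr, K2CO3, DMF, rt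
Reagents that add atoms: benzyl bromide, BrCc1ccccc1
Why: SN2 O-alkylation of the carboxylate by a benzylic halide; the conjugated alkyne is inert to carbonate at room temperature.

Step 2
Reactants: 3 acetyl chloride; 4 1,1-dichloroethene
Product: 6 4,4-dichlorobut-3-en-2-one, via 4,4,4-trichlorobutan-2-one 5 (not isolated)
Conditions: AlCl3, CH2Cl2, 0 °C to rt; ice–H2O; distillation (loss of HCl)
Reagents that add atoms: none
Why: Lewis-acid-mediated acylation of an alkene (aliphatic Friedel–Crafts reaction): the acylium ion adds to the CH2 terminus of 4, the dichloro carbocation captures chloride to give 5, and β-elimination of HCl into conjugation with the ketone should give 6.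

Step 3
Reactants: 6 4,4-dichlorobut-3-en-2-one
Product: 7 4,4-dimethoxybut-3-en-2-one
Conditions: NaOMe (2.2 equiv), MeOH, 0 °C to rt
Reagents that add atoms: sodium methoxide, [Na+].[O-]C
Why: Twofold addition–elimination (nucleophilic vinylic substitution) of methoxide at the β-carbon of the enone, each exchange activated by the carbonyl group.

Step 4
Reactants: 7 4,4-dimethoxybut-3-en-2-one
Product: 8 1,1-dimethoxy-3-(trimethylsilyloxy)buta-1,3-diene
Conditions: Me3SiCl, Et3N, ZnCl2 (cat.), toluene, 40 °C; filtration, distillation under reduced pressure
Reagents that add atoms: chlorotrimethylsilane, C[Si](C)(C)Cl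
Why: Silyl enol ether formation by soft enolization at the only enolizable position, the acetyl methyl group of vinylogous ester 7, should give the cross-conjugated 2-silyloxydiene.

Step 5
Reactants: 8 1,1-dimethoxy-3-(trimethylsilyloxy)buta-1,3-diene; 2 benzyl oct-2-ynoate
Product: 11 benzyl 4-hydroxy-2-methoxy-6-pentylbenzoate, via cyclohexadiene cycloadduct 9 (not isolated), via aryl trimethylsilyl ether 10 (not isolated)
Conditions: neat, 8 (2 equiv), 120 °C, sealed tube, argon; then 0.5 M HCl, THF, rt
Reagents that add atoms: none
Why: This is a normal-electron-demand Diels–Alder reaction of a 1,1-dialkoxy-3-silyloxybutadiene with an acetylenic ester followed by aromatization, a known route to resorcylate esters. The diene HOMO has its largest coefficient at the terminal CH2 and the ynoate LUMO at the pentyl-bearing β-carbon, so bond formation is concerted but asynchronous, the CH2–Cβ bond leading and the bond from the ketene-acetal carbon to Cα following. The six-membered carbocycle of ring B is closed by this (4+2) cycloaddition, which forms the C5–C6 and C1–C2 bonds and gives 1,4-cyclohexadiene 9. At the reaction temperature 9 should aromatize by 1,4-elimination of methanol from the ketal carbon and the ring CH2 to give silyl ether 10, and the dilute-acid work-up hydrolyses the aryl O–Si bond to the phenol. No stereocenter is formed. The only selectivity needed is regiochemical, the ester next to the ketal carbon, and it is secured by the matched polarization of the partners: three oxygen donors push toward the CH2 terminus of 8 and the ester pulls toward Cβ of 2. Heating is needed because a β-alkyl ynoate is only a modest dienophile, and the excess of diene covers its thermal losses.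

Step 6
Reactants: 12 olivetolic acid (2,4-dihydroxy-6-pentylbenzoic acid)
Product: 13 methyl 2-hydroxy-4-methoxy-6-pentylbenzoate
Conditions: MeI (2.2 equiv), K2CO3, acetone, 40 °C
Reagents that add atoms: iodomethane, CI
Why: Carboxylate O-alkylation and Williamson etherification; with a limited amount of MeI only the more acidic, non-hydrogen-bonded C4–OH should be alkylated, the C2–OH chelated to the carbonyl staying free.

Step 7
Reactants: 13 methyl 2-hydroxy-4-methoxy-6-pentylbenzoate
Product: 14 2-hydroxy-4-methoxy-6-pentylbenzoic acid
Conditions: KOH, DMSO–H2O, 80 °C; then cold 1 M HCl
Reagents that add atoms: potassium hydroxide, [K+].[OH-]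
Why: Saponification (BAc2) of a hindered, chelated salicylate ester, which needs the enhanced hydroxide reactivity of aqueous DMSO; the aryl methyl ether is inert and the acid is liberated cold to avoid decarboxylation.

Step 8
Reactants: 11 benzyl 4-hydroxy-2-methoxy-6-pentylbenzoate; 14 2-hydroxy-4-methoxy-6-pentylbenzoic acid
Product: 16 benzyl 4-[(2-hydroxy-4-methoxy-6-pentylbenzoyl)oxy]-2-methoxy-6-pentylbenzoate, via mixed trifluoroacetic anhydride 15 (not isolated)
Conditions: (CF3CO)2O, toluene, rt
Reagents that add atoms: none
Why: Depside esterification by the mixed-anhydride method: trifluoroacetic anhydride turns the electron-rich, di-ortho-substituted acid 14 into the acylium-like donor 15, which acylates the only free hydroxyl of 11; the C2–OH of 14 is held in its hydrogen bond and the C2 oxygen of 11 is a methyl ether, so a single aryl ester can form.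

Step 9
Reactants: 16 benzyl 4-[(2-hydroxy-4-methoxy-6-pentylbenzoyl)oxy]-2-methoxy-6-pentylbenzoate
Product: 17 4-[(2-hydroxy-4-methoxy-6-pentylbenzoyl)oxy]-2-methoxy-6-pentylbenzoic acid
Conditions: H2 (1 atm), Pd/C (10% Pd on carbon), EtOAc, rt
Reagents that add atoms: none
Why: Hydrogenolysis of the benzylic C–O bond over Pd/C under neutral conditions; aryl esters, aryl methyl ethers and phenols are untouched, so the depside link should survive.

Step 10
Reactants: 17 4-[(2-hydroxy-4-methoxy-6-pentylbenzoyl)oxy]-2-methoxy-6-pentylbenzoic acid
Product: 18 perlatolic acid
Conditions: BCl3 (3.5 equiv), CH2Cl2, −78 to 0 °C; then ice–H2O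
Reagents that add atoms: none
Why: Chelation-controlled ether cleavage: BCl3 binds the carboxyl group and the ortho methoxy oxygen of ring B in a six-membered chelate and chloride removes the methyl group by SN2 attack; the ring A methoxy group, para to its carbonyl, cannot chelate and should remain, and the aryl ester is not expected to be attacked at low temperature.

## Compound list

1 | oct-2-ynoic acid | CCCCCC#CC(=O)O | starting material
2 | benzyl oct-2-ynoate | CCCCCC#CC(=O)OCc1ccccc1 | intermediate
3 | acetyl chloride | CC(=O)Cl | starting material
4 | 1,1-dichloroethene | C=C(Cl)Cl | starting material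
5 | 4,4,4-trichlorobutan-2-one | CC(=O)CC(Cl)(Cl)Cl | intermediate
6 | 4,4-dichlorobut-3-en-2-one | CC(=O)C=C(Cl)Cl | intermediate
7 | 4,4-dimethoxybut-3-en-2-one | CC(=O)C=C(OC)OC | intermediate
8 | 1,1-dimethoxy-3-(trimethylsilyloxy)buta-1,3-diene | C=C(O[Si](C)(C)C)C=C(OC)OC | intermediate
9 | benzyl 6,6-dimethoxy-2-pentyl-4-(trimethylsilyloxy)cyclohexa-1,4-diene-1-carboxylate | CCCCCC1=C(C(=O)OCc2ccccc2)C(OC)(OC)C=C(O[Si](C)(C)C)C1 | intermediate
10 | benzyl 2-methoxy-6-pentyl-4-(trimethylsilyloxy)benzoate | CCCCCc1cc(O[Si](C)(C)C)cc(OC)c1C(=O)OCc1ccccc1 | intermediate
11 | benzyl 4-hydroxy-2-methoxy-6-pentylbenzoate | CCCCCc1cc(O)cc(OC)c1C(=O)OCc1ccccc1 | intermediate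
12 | olivetolic acid (2,4-dihydroxy-6-pentylbenzoic acid) | CCCCCc1cc(O)cc(O)c1C(=O)O | starting material
13 | methyl 2-hydroxy-4-methoxy-6-pentylbenzoate | CCCCCc1cc(OC)cc(O)c1C(=O)OC | intermediate
14 | 2-hydroxy-4-methoxy-6-pentylbenzoic acid | CCCCCc1cc(OC)cc(O)c1C(=O)O | intermediate
15 | 2-hydroxy-4-methoxy-6-pentylbenzoic trifluoroacetic anhydride | CCCCCc1cc(OC)cc(O)c1C(=O)OC(=O)C(F)(F)F | intermediate
16 | benzyl 4-[(2-hydroxy-4-methoxy-6-pentylbenzoyl)oxy]-2-methoxy-6-pentylbenzoate | CCCCCc1cc(OC(=O)c2c(O)cc(OC)cc2CCCCC)cc(OC)c1C(=O)OCc1ccccc1 | intermediate
17 | 4-[(2-hydroxy-4-methoxy-6-pentylbenzoyl)oxy]-2-methoxy-6-pentylbenzoic acid | CCCCCc1cc(OC(=O)c2c(O)cc(OC)cc2CCCCC)cc(OC)c1C(=O)O | intermediate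
18 | perlatolic acid (2-hydroxy-4-[(2-hydroxy-4-methoxy-6-pentylbenzoyl)oxy]-6-pentylbenzoic acid) | CCCCCc1cc(OC(=O)c2c(O)cc(OC)cc2CCCCC)cc(O)c1C(=O)O | target

## Step count and risks

Total step count: 10. Longest linear sequence: 7 steps (steps 2, 3, 4, 5, 8, 9, 10, from acetyl chloride and 1,1-dichloroethene).

**Step 5 (key step).** The cycloaddition to a β-alkyl ynoate may be slow enough that thermal oligomerization or adventitious hydrolysis of the very electron-rich diene outruns it. Aromatization may also stall at the ketal stage, so that hydrolysis on work-up competes with loss of methanol. The fallback gives up ring construction and differentiates the oxygens of a preformed resorcylate. It sets out from 12. Benzylation of the carboxylate and of the non-chelated C4–OH (BnBr, 2.1 equiv, K2CO3, DMF) should give benzyl 4-(benzyloxy)-2-hydroxy-6-pentylbenzoate F1. Forced methylation of the chelated phenol of F1 (MeI, K2CO3, DMF, 60 °C) gives benzyl 4-(benzyloxy)-2-methoxy-6-pentylbenzoate F2. Hydrogenolysis of both benzyl groups of F2 (H2, Pd/C, EtOAc) gives 4-hydroxy-2-methoxy-6-pentylbenzoic acid F3. Carboxylate-selective benzylation of F3 (BnBr, KHCO3, DMF) then comes back to the route at 11.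

**Step 10.** Demethylation may be slow because the chelate runs through an acyloxyboron species and not a neutral carbonyl. Warming to force it may bring acyl–oxygen cleavage of the depside link, attack on the ring A methyl ether, or decarboxylation during work-up. The fallback moves the demethylation to the stage where only ring B is present. It sets out from 11. BCl3 in CH2Cl2 at −78 to 0 °C, directed by the ester carbonyl, should give benzyl 2,4-dihydroxy-6-pentylbenzoate F4. Coupling of F4 with 14 under the conditions of step 8 acylates the non-chelated C4–OH in preference to the chelated C2–OH and gives benzyl 2-hydroxy-4-[(2-hydroxy-4-methoxy-6-pentylbenzoyl)oxy]-6-pentylbenzoate F5. Hydrogenolysis of F5 (H2, Pd/C, EtOAc) comes back to the route at 18.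

**Step 8.** The mixed anhydride may acylate the C2–OH of a second molecule of 14 (self-condensation). Trifluoroacetylation of 11 may compete, or acyl transfer from so hindered a donor may simply be slow. The fallback protects the ring A phenol and uses an acid chloride. It sets out from 13. Benzylation of the chelated phenol (BnBr, K2CO3, DMF, 60 °C) gives methyl 2-(benzyloxy)-4-methoxy-6-pentylbenzoate F6. Saponification of F6 (KOH, DMSO–H2O, 100 °C) gives 2-(benzyloxy)-4-methoxy-6-pentylbenzoic acid F7. Oxalyl chloride with catalytic DMF in CH2Cl2 converts F7 into 2-(benzyloxy)-4-methoxy-6-pentylbenzoyl chloride F8. Acylation of 11 with F8 (Et3N, catalytic DMAP, CH2Cl2) gives benzyl 4-{[2-(benzyloxy)-4-methoxy-6-pentylbenzoyl]oxy}-2-methoxy-6-pentylbenzoate F9. Hydrogenolysis of both benzyl groups of F9 (H2, Pd/C, EtOAc) comes back to the route at 17.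

**Step 7.** Hydrolysis of the hindered, chelated ester may be sluggish, and the forcing alkaline conditions or the acidification may cause decarboxylation of the electron-rich salicylic acid. The fallback avoids hydrolysis by carrying the carboxyl as a benzyl ester. It sets out from 12. Carboxylate benzylation (BnBr, KHCO3, DMF) gives benzyl 2,4-dihydroxy-6-pentylbenzoate F4, the ester also met in the fallback for step 10. Methylation of the non-chelated phenol of F4 (MeI, 1.1 equiv, K2CO3, acetone) gives benzyl 2-hydroxy-4-methoxy-6-pentylbenzoate F10. Hydrogenolysis of F10 (H2, Pd/C, EtOAc) comes back to the route at 14.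

## Further compounds

F1 | step 5 | benzyl 4-(benzyloxy)-2-hydroxy-6-pentylbenzoate | CCCCCc1cc(OCc2ccccc2)cc(O)c1C(=O)OCc1ccccc1
F2 | step 5 | benzyl 4-(benzyloxy)-2-methoxy-6-pentylbenzoate | CCCCCc1cc(OCc2ccccc2)cc(OC)c1C(=O)OCc1ccccc1
F3 | step 5 | 4-hydroxy-2-methoxy-6-pentylbenzoic acid | CCCCCc1cc(O)cc(OC)c1C(=O)O
F4 | step 10 | benzyl 2,4-dihydroxy-6-pentylbenzoate | CCCCCc1cc(O)cc(O)c1C(=O)OCc1ccccc1
F5 | step 10 | benzyl 2-hydroxy-4-[(2-hydroxy-4-methoxy-6-pentylbenzoyl)oxy]-6-pentylbenzoate | CCCCCc1cc(OC(=O)c2c(O)cc(OC)cc2CCCCC)cc(O)c1C(=O)OCc1ccccc1
F6 | step 8 | methyl 2-(benzyloxy)-4-methoxy-6-pentylbenzoate | CCCCCc1cc(OC)cc(OCc2ccccc2)c1C(=O)OC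
F7 | step 8 | 2-(benzyloxy)-4-methoxy-6-pentylbenzoic acid | CCCCCc1cc(OC)cc(OCc2ccccc2)c1C(=O)O
F8 | step 8 | 2-(benzyloxy)-4-methoxy-6-pentylbenzoyl chloride | CCCCCc1cc(OC)cc(OCc2ccccc2)c1C(=O)Cl
F9 | step 8 | benzyl 4-{[2-(benzyloxy)-4-methoxy-6-pentylbenzoyl]oxy}-2-methoxy-6-pentylbenzoate | CCCCCc1cc(OC(=O)c2c(OCc3ccccc3)cc(OC)cc2CCCCC)cc(OC)c1C(=O)OCc1ccccc1
F10 | step 7 | benzyl 2-hydroxy-4-methoxy-6-pentylbenzoate | CCCCCc1cc(OC)cc(O)c1C(=O)OCc1ccccc1
A1 | alternative 1 | 1-fluoro-3,5-dimethoxybenzene | COc1cc(F)cc(OC)c1
A2 | alternative 1 | pentyllithium | [Li]CCCCC
A3 | alternative 1 | 3,5-dimethoxybenzyne (1,2-didehydro-3,5-dimethoxybenzene) | COC1=CC(OC)=CC#C1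
A4 | alternative 1 | 2,4-dimethoxy-6-pentylbenzoic acid | CCCCCc1cc(OC)cc(OC)c1C(=O)O
A5 | alternative 2 | 1-methoxy-1,3-bis(trimethylsilyloxy)buta-1,3-diene | C=C(O[Si](C)(C)C)C=C(OC)O[Si](C)(C)C
A6 | alternative 2 | 1,1-dimethoxyoct-1-en-3-one | CCCCCC(=O)C=C(OC)OC
A7 | alternative 2 | methyl 2-hydroxy-4-methoxy-6-pentylbenzoate | CCCCCc1cc(OC)cc(O)c1C(=O)OC
A8 | alternative 3 | benzyl 3,5,7-trioxododecanoate | CCCCCC(=O)CC(=O)CC(=O)CC(=O)OCc1ccccc1
A9 | alternative 3 | benzyl 2,4-dihydroxy-6-pentylbenzoate | CCCCCc1cc(O)cc(O)c1C(=O)OCc1ccccc1
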